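Slowness is what the runs show first: delta needs 25.0 h to put 51.5% of its free monomer into chains.

| setting | delta | theta | violet | red | teal | grey |
|---|---|---|---|---|---|---|
| free monomer | 0.10 M | 0.050 M | 0.10 M | 0.10 M | 0.10 M | 0.10 M (fed, over 20.0 h) |
| transfer agent | 0.030 M | 0.030 M | 0.0300 M | 0.0300 M | 0.0300 M | 0.0300 M |
| initiator | 0.20 mM | 0.20 mM | 0.20 mM | 0.20 mM | 0.20 mM | 0.20 mM |
| remark | run made earlier | run made earlier | a single well-mixed tank run continuously and read at steady state, 125 h in it on average | a closed flask charged with all of it at once and left for 25 h | a single well-mixed tank run continuously and read at steady state, 25 h in it on average | a stirred flask in which free monomer is dosed at a steady rate over 20.0 h without added volume, worked up at 25 h |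
| time |  |  |  | 25 h |  | 25 h |

| run | time / h | monomer in chains / % | free monomer / % |
|---|---|---|---|
| delta | 2.00 | 4.4 | 92.1 |
| delta | 5.00 | 13.6 | 76.5 |
| delta | 10.0 | 26.8 | 57.7 |
| delta | 25.0 | 51.5 | 26.7 |
| theta | 1.33 | 1.4 | 97.7 |
| theta | 2.50 | 4.2 | 93.1 |
| theta | 4.00 | 7.3 | 87.4 |
| theta | 5.00 | 9.5 | 83.2 |

(readings scatter by 0.5 percentage points)

* the set-up with the highest amount of monomer in chains at the outlet or at the end, in percent of the free monomer put in ("none" if the first two lie within 2 percentage points) (violet / red / teal / grey / none)
* amount of monomer in chains at the outlet or at the end, in percent of the free monomer put in, violet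
* amount of monomer in chains at the outlet or at the end, in percent of the free monomer put in, red
* amount of monomer in chains at the outlet or at the end, in percent of the free monomer put in, teal
* amount of monomer in chains at the outlet or at the end, in percent of the free monomer put in, grey

- the stated concentrations are those of everything mixed, before any reaction; amounts are the same in each set-up
- the feed brings no volume worth counting
- the earlier runs were made in a closed, stirred flask

Read the rate rather than the amounts. Between 10.0 h and 25.0 h, delta is read as making chains at a rate of kc[free monomer], and this chain constant, a pseudo-first-order constant read against the logarithmic mean of free monomer, reads kc = 0.0409 h⁻¹. The delta readings show two slowings of the rate from kc times the charge. Between 2.00 h and 5.00 h the constant reads 0.0365 h⁻¹, a start-up slowing of 1.12. The falling free monomer then slows it by 3.75 at 25.0 h, which is 0.573 in powers of ten. Of that power, the exposure kc·t supplies 0.444, and the rest is read as side loss.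

With first-order loss at a standing kc, a closed flask divides its rate by the exponential of the exposure, while a tank at steady state divides it by one plus the exposure. Delta keeps 80.4% of what chain making without side loss gives, and this reckoning applies that share throughout. Teal has exposure 1.02, violet 5.12, and grey, counted from the middle of its dosing, 0.614. That gives violet 67.3%, teal 40.7% and grey 36.9%, while red repeats delta at 51.5%. Violet has the largest exposure.

The forecast, reckoned differently, names violet, with 67%, 51.5%, 42% and 37% for violet, red, teal and grey: “Violet is best, assuming the tanks run at full radical activity.”

The flask gives violet, with 65.4%, 51.4%, 40.1% and 38.3% in the same order.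

    free monomer + living end → monomer in chains + living end, rate k1*[living end]*[free monomer] (k = 0.0620 L mol⁻¹ s⁻¹)
    free monomer + initiator → living end + monomer in chains (k = 0.00180 L mol⁻¹ s⁻¹)
    2 free monomer → homo dimer (k = 3.60 × 10⁻⁵ L mol⁻¹ s⁻¹)
    living end + transfer agent → dead chain (kL = 5.00 × 10⁻⁵ L mol⁻¹ s⁻¹)

The half-life of the living end against transfer agent, 130 h, is longer than the 25 h of red, and red holds 1.88 × 10⁻⁴ M of living end at 12.5 h and 1.76 × 10⁻⁴ M at 25.0 h. Teal, at 0.0461 M free monomer, returns by the same reckoning a constant of 0.0348 h⁻¹, lower than the 0.0409 h⁻¹ read from delta. For the neighbour of grey charged with 5.0 × 10⁻⁴ M of initiator, taking the constant in proportion to the initiator charge gives 0.102 h⁻¹, and first-order loss at that constant under the dosing then reckons 25.5% free monomer at the end. The computed neighbour holds 24.6% free monomer and 68.1% in chains.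

The data are simulated for substances that don't exist; the scatter is artificial.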